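23.9 min⁻¹ is what the summer run gives for the quantity I choose the next flask by. Take the product as a fraction of the solid substrate charged, divide by the load (catalyst charged as a fraction of that solid), and divide by the time: that is the turnover rate, or turnover frequency.

| flask | solid substrate | reagent | free catalyst | temperature | remark | time |
|---|---|---|---|---|---|---|
| autumn | 0.020 M | 0.036 M | 4.5 µM | 10 °C | run made earlier |  |
| winter | 0.020 M | 0.036 M | 13 µM | 32 °C | run made earlier |  |
| summer | 0.011 M | 0.036 M | 20 µM | 10 °C | run made earlier |  |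
| gamma | 0.020 M | 0.0500 M | 20 µM | 15 °C |  | 15 min |
| beta | 0.020 M | 0.0360 M | 20 µM | 0 °C |  | 15 min |
| delta | 0.0050 M | 0.0800 M | 20 µM | 40 °C |  | 15 min |
| zeta | 0.012 M | 0.0360 M | 12 µM | 15 °C |  | 15 min |
| theta | 0.020 M | 0.0360 M | 6.0 µM | 30 °C |  | 15 min |
| epsilon | 0.020 M | 0.0250 M | 20 µM | 0 °C |  | 15 min |

autumn run (percent of the solid substrate charged)

| time / min | product / % | solid substrate / % |
|---|---|---|
| 0.500 | 0.4 | 90.4 |
| 0.833 | 0.3 | 84.1 |
| 1.33 | 1.2 | 76.6 |
| 2.00 | 0.6 | 68.1 |
| 3.00 | 2.7 | 58.9 |
| 4.00 | 3.1 | 52.4 |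
| 6.00 | 3.6 | 43.6 |

winter run (percent of the solid substrate charged)

| time / s | product / % | solid substrate / % |
|---|---|---|
| 10.0 | 0.8 | 96.3 |
| 20.0 | 0 | 92.4 |
| 40.0 | 1.0 | 86.6 |
| 60.0 | 0 | 81.3 |
| 80.0 | 0.5 | 76.1 |
| 90.0 | 0.8 | 74.7 |
| 120 | 0.3 | 67.5 |

summer run (percent of the solid substrate charged)

| time / min | product / % | solid substrate / % |
|---|---|---|
| 1.33 | 8.0 | 55.8 |
| 2.50 | 13.0 | 28.6 |
| 4.00 | 19.0 | 4.9 |
| 5.00 | 24.3 | 0.3 |
| 6.00 | 26.1 | 0.3 |

(standard deviation of a reading: 0.5 percentage points)

- solid substrate is a solid; its amount is given per volume of the solution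
- at the start none of the solid substrate is in solution
- what has only dissolved of solid substrate counts as not reacted

* ranking by amount of product, in percent of the solid substrate charged, from high to low, at 15 min (gamma / beta / delta / zeta / theta / epsilon)
* the amount of product, in percent of the solid substrate charged of the flask you put first, at 15 min
* the amount of product, in percent of the solid substrate charged of the flask you put last, at 15 min

Last readings of the three runs, as product ÷ load ÷ time:

summer, 10 °C: 26.1% ÷ 0.182% ÷ 6.00 min = 23.9 min⁻¹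

autumn, 10 °C: 3.6% ÷ 0.0225% ÷ 6.00 min = 26.7 min⁻¹

winter, 32 °C: 0.3% ÷ 0.0650% ÷ 120 s = 2.31 min⁻¹

Summer and autumn differ in load by a factor of 8.09, yet their rates lie close together, so at that temperature and reagent charge, over those 6.00 min, I can count turnovers and multiply by the load. The winter reading carries a scatter of 0.5 percentage points, so its rate is rough. Still, it is lower, and because of that I won't pay for turnovers with heat.

I charge beta next. It is colder than any run, so I give it the summer rate and no bonus. Theta is warm, so it gets the winter rate: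

beta: 23.9 min⁻¹ × 15 min × 0.100% = 35.9%

theta: 2.31 min⁻¹ × 15 min × 0.0300% = 1.04%

I put beta first and theta last. Epsilon shares beta's load and temperature but has less reagent, an effect no run tested, so I place it second on a guess.

The forecast differs from me at the top: it gives gamma > zeta > beta > epsilon > delta > theta, with 24% for its first flask, close to the last summer reading taken over, and 0.3% for its last, and it reads the winter run as, in its words, “steep thermal catalyst death”.

The flasks give beta > epsilon > delta > gamma > zeta > theta, with 55.0% and 2.84%.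

    reagent + free catalyst ⇌ catalyst intermediate A (K = 46.0 M⁻¹, k = 350 M⁻¹ s⁻¹, Ea = 40.0 kJ mol⁻¹, ΔH = −44.0 kJ mol⁻¹)
    starting material + catalyst intermediate A ⇌ catalyst intermediate B (K = 1200 M⁻¹, k = 480 M⁻¹ s⁻¹, Ea = 37.0 kJ mol⁻¹, ΔH = −22.0 kJ mol⁻¹)
    catalyst intermediate B ⇌ catalyst intermediate C (K = 2.20, k = 13.0 s⁻¹, Ea = 60.0 kJ mol⁻¹, ΔH = −64.0 kJ mol⁻¹)
    catalyst intermediate C → free catalyst + product (k = 8.90 s⁻¹, Ea = 67.0 kJ mol⁻¹)
    solid substrate ⇌ starting material, rate k5*(cs5 - [starting material]) while solid is left; crystals form when [starting material] > cs5 (solubility = 12.0 mM, k = 0.00620 s⁻¹)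
    free catalyst ⇌ dormant form (K = 30.0, k = 0.00450 s⁻¹, Ea = 86.0 kJ mol⁻¹, ΔH = 6.00 kJ mol⁻¹)
    (constants at 0 °C)

Beta's product converts to 36.6 min⁻¹, and theta's to 6.31 min⁻¹, a quarter of the summer rate. At 15.0 min theta holds 96.3% of its catalyst as dormant form, beta 73.7%. The neighbour is theta itself, with its charges and temperature held, read at 1.0 h instead. Its load stays the same, so I carry theta's rate forward:

6.31 min⁻¹ × 60.0 min × 0.0300% = 11.4%

At that time 93% of the reagent in the neighbour flask is still unbound, and that flask holds 12.6% product.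

The data were generated by integration on assumed constants; noise was put on by code.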